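## Retrosynthetic overview
1. Cut both C–C bonds of the CH2 bridge. This gives (2S)-pinocembrin (bought, carrying the only stereocentre and three of the four rings), a C1 iminium salt, and 6-ethyl-4-hydroxy-5-methyl-2-pyrone.
2. Open the pyrone by a retro-oxa-6π electrocyclisation to an enol acylketene. The ketene comes from a tert-butyl 3,5-dioxo ester by thermal loss of t-BuOH.
3. The 3,5-dioxo ester comes from γ-acylation of the dianion of tert-butyl 3-oxopentanoate with the propionyl Weinreb amide.
4. Ring order: the pyrone is made first and is the only ring built. The methylene bridge is then attached to C8 of the intact flavanone.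

Assumption: natural (2S)-(−)-pinocembrin (CAS 480-39-7) and tert-butyl 3-oxopentanoate are taken as catalogue items, and the ee of the pinocembrin lot is checked by chiral HPLC before use.

## Route

Step 1
Reactants: 1 tert-butyl 3-oxopentanoate; 2 N-methoxy-N-methylpropanamide
Product: 5 tert-butyl 4-methyl-3,5-dioxoheptanoate, via ester dianion 3 (not isolated), via Weinreb adduct 4 (not isolated)
Conditions: NaH (1.1 equiv), THF, 0 °C; n-BuLi (1.05 equiv), 0 °C; 2 (1.0 equiv), −78 → 0 °C; 1 M HCl, 0 °C
Reagents that add atoms: none
Why: In this Huckin–Weiler dianion acylation the doubly deprotonated β-keto ester reacts only at its more basic γ-carbon, and as a Weinreb ketone synthesis the chelated adduct 4 holds until the acid quench, so neither over-addition nor quenching of unreacted dianion by the more acidic product occurs; the new C4 centre is racemic, enolisable and erased in step 2.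

Step 2
Reactants: 5 tert-butyl 4-methyl-3,5-dioxoheptanoate
Product: 8 6-ethyl-4-hydroxy-5-methyl-2H-pyran-2-one, via keto acylketene 6 (not isolated), via enol acylketene 7 (not isolated)
Conditions: PhMe (0.05 M), reflux (110 °C), 3 h, t-BuOH distilled off
Reagents that add atoms: none
Why: A tert-butyl β-keto ester loses t-BuOH on heating through a six-centre retro-ene-type elimination to give acylketene 6, whose enol 7 is a 1-oxatriene (ketone O and ketene carbon cis on the C3=C4 double bond) that closes irreversibly by oxa-6π electrocyclisation to the 2-pyrone, with dilution suppressing ketene dimerisation; no stereocentre is left in 8.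

Step 3
Reactants: 8 6-ethyl-4-hydroxy-5-methyl-2H-pyran-2-one; 9 (2S)-pinocembrin, i.e. (2S)-5,7-dihydroxy-2-phenylchroman-4-one
Product: 12 (2S)-8-[(6-ethyl-4-hydroxy-5-methyl-2-oxo-2H-pyran-3-yl)methyl]-5,7-dihydroxy-2-phenyl-2,3-dihydro-4H-chromen-4-one, via Mannich base 10 (not isolated), via pyrone methide 11 (not isolated)
Conditions: 8 added slowly to CH2=NMe2+ I− (1.0 equiv), MeCN, 0 °C → rt, 1 h; then 9 (2.0 equiv), NaOAc (1.0 equiv), AcOH (10 vol %), 60 °C, 6 h, N2; SiO2, then C18 HPLC (removes the 6-isomer, recovers 9)
Reagents that add atoms: Eschenmoser's salt (N,N-dimethylmethyleneiminium iodide), C=[N+](C)C.[I-]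
Why: A Mannich reaction at C3 (the only free nucleophilic carbon of 8) followed by buffered β-elimination of Me2NH gives the very electrophilic alkylidene-1,3-dicarbonyl 11, which the phloroglucinol A ring of 9 (in excess) captures by Friedel–Crafts-type conjugate addition (carba-Betti coupling) at C8 and C6 in roughly equal parts, so 12 is isolated by chromatography; no stereocentre is made, and C2 of 9 is kept because the pH 4–5 buffer shuts off the base-induced retro-oxa-Michael (chalcone) racemisation.

## Compound list
1 | tert-butyl 3-oxopentanoate | CCC(=O)CC(=O)OC(C)(C)C | starting material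
2 | N-methoxy-N-methylpropanamide | CCC(=O)N(C)OC | starting material
3 | lithium sodium 1-tert-butoxypenta-1,3-diene-1,3-diolate (α,γ-dianion of 1) | CC=C([O-])C=C([O-])OC(C)(C)C.[Li+].[Na+] | intermediate
4 | lithium sodium salt of tert-butyl 5-hydroxy-5-[methoxy(methyl)amino]-4-methyl-3-oxoheptanoate (5-alkoxide, ester enolate) | CCC([O-])(N(C)OC)C(C)C(=O)C=C([O-])OC(C)(C)C.[Li+].[Na+] | intermediate
5 | tert-butyl 4-methyl-3,5-dioxoheptanoate (racemic at C4, keto/enol mixture) | CCC(=O)C(C)C(=O)CC(=O)OC(C)(C)C | intermediate
6 | 4-methylhept-1-ene-1,3,5-trione (keto acylketene) | CCC(=O)C(C)C(=O)C=C=O | intermediate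
7 | (3E)-3-hydroxy-4-methylhepta-1,3-diene-1,5-dione (enol acylketene) | CCC(=O)/C(C)=C(\C=C=O)O | intermediate
8 | 6-ethyl-4-hydroxy-5-methyl-2H-pyran-2-one | CCc1oc(=O)cc(O)c1C | intermediate
9 | (2S)-pinocembrin | Oc1cc(O)c2c(c1)O[C@H](c1ccccc1)CC2=O | starting material
10 | 3-[(dimethylamino)methyl]-6-ethyl-4-hydroxy-5-methyl-2H-pyran-2-one | CCc1oc(=O)c(CN(C)C)c(O)c1C | intermediate
11 | 6-ethyl-5-methyl-3-methylidene-2H-pyran-2,4(3H)-dione | CCC1=C(C)C(=O)C(=C)C(=O)O1 | intermediate
12 | (2S)-8-[(6-ethyl-4-hydroxy-5-methyl-2-oxo-2H-pyran-3-yl)methyl]-5,7-dihydroxy-2-phenyl-2,3-dihydro-4H-chromen-4-one | CCc1oc(=O)c(Cc2c(O)cc(O)c3c2O[C@H](c2ccccc2)CC3=O)c(O)c1C | target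

## Totals
Total step count: 3.
Longest linear sequence: 3 (1 → 5 → 8 → 12).

## Steps most likely to fail

**1. Step 3 (highest risk).**
- C6 and C8 of 9 carry the same set of activating oxygens. Acid-side C-alkylations of pinocembrin and naringenin (prenylation, o-hydroxybenzylation) give the 6- and 8-isomers in comparable amounts, so about 25–35 % of 12 is expected after separation.
- The methylene-bis-pyrone homodimer and the 6,8-bis-adduct also compete. The slow inverse addition of 8 and the excess of 9 are there to limit them.
- The isomer is assigned by HMBC: the chelated 5-OH correlates to a C6–H carbon in 12. The ee is checked by chiral HPLC.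
- Fallback, setting out from 8 and coming back at 12. The nucleophile is changed to a flavanone whose C6 is shielded. Compound 8 is taken through 10 and 11 as before but trapped with natural (2S)-alpinetin F1 (7-hydroxy-5-methoxyflavanone, bought). Its 5-OMe methyl group is turned towards C6 by the peri carbonyl, and its only free phenol (7-OH) is expected to direct attack to C8. This gives the 5-O-methyl ether of the target F2. The peri methoxy group alone is then cleaved by chelation-controlled demethylation with BCl3 (5 equiv, CH2Cl2, −78 → 0 °C) to give 12. The ee is rechecked, because a Lewis acid could open ring C.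

**2. Step 1.**
- Addition of a secondary γ-carbanion to the Weinreb amide can be sluggish, and the triketide can suffer retro-Claisen cleavage on work-up. The expected yield is about 55–65 %.
- Fallback, setting out from 1 and coming back at 5. Acylation is replaced by aldol addition and oxidation. Dianion 3, made from 1 as before, is added to propanal (THF, −78 °C) to give tert-butyl 5-hydroxy-4-methyl-3-oxoheptanoate F3 as a diastereomer mixture, which is of no consequence. Dess–Martin periodinane (CH2Cl2, rt) then oxidises the carbinol to 5.

**3. Step 2.**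
- Competing loss of the tert-butyl group followed by decarboxylation, or ketene dimerisation, would lower the yield. About 70–80 % is expected.
- Fallback, setting out from 5 and coming back at 8. The thermal ring closure is replaced by an ionic lactonisation. TFA (CH2Cl2, 0 °C) cleaves the ester to 4-methyl-3,5-dioxoheptanoic acid F4, which is used at once because it decarboxylates on standing. TFAA (0 °C → rt) activates it as the mixed anhydride, and the C5 enol oxygen closes the ring to 8.

## Further compounds
F1 | step 3 | (2S)-alpinetin, (2S)-7-hydroxy-5-methoxy-2-phenylchroman-4-one (bought) | Oc1cc(OC)c2c(c1)O[C@H](c1ccccc1)CC2=O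
F2 | step 3 | (2S)-8-[(6-ethyl-4-hydroxy-5-methyl-2-oxo-2H-pyran-3-yl)methyl]-7-hydroxy-5-methoxy-2-phenyl-2,3-dihydro-4H-chromen-4-one | CCc1oc(=O)c(Cc2c(O)cc(OC)c3c2O[C@H](c2ccccc2)CC3=O)c(O)c1C
F3 | step 1 | tert-butyl 5-hydroxy-4-methyl-3-oxoheptanoate (racemic diastereomer mixture) | CCC(O)C(C)C(=O)CC(=O)OC(C)(C)C
F4 | step 2 | 4-methyl-3,5-dioxoheptanoic acid | CCC(=O)C(C)C(=O)CC(=O)O
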